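**Retrosynthetic overview**

- Target 13 comes from hexamethyl ether 12 by cleavage of six aryl methyl ethers. The C5 styryl double bond of 12 comes from aldehyde 10 and phosphonate 11 by Horner–Wadsworth–Emmons olefination. Aldehyde 10 comes from ester 8, which is the O-methylated form of phenol 7.
- Key disconnection in 7: the C3–aryl bond and the O1–C2 bond of the dihydrofuran ring are cut together. This gives boronic acid 5 and 2-hydroxystilbene 4, whose two alkene carbons become C3 and C2.
- Feature used: C2 is benzylic to the para-oxygenated ring B, so it is a latent p-quinone methide carbon that the ring A oxygen O1 can attack. C3 carries the 3,5-dioxygenated aryl group, which palladium delivers.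
- Stilbene 4 comes from iodophenol 1 and styrene 2 by Mizoroki–Heck coupling and removal of the acetate.
- Ring order: all four benzene rings are bought. The dihydrofuran ring (O1–C2–C3–C3a–C7a) is the only ring formed, in step 3.

Key step: step 3

Remark: positions follow the 2,3-dihydro-1-benzofuran numbering of the target; ring A is its benzo ring and ring B the aryl ring on C2. The (S)-ligand in step 3 is assumed to give the 3S series; a first run should settle the sense of induction, and the (R)-ligand is taken if it is opposite.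

**Route**

Step 1
Reactants: 1 methyl 4-hydroxy-3-iodobenzoate; 2 (4-ethenyl-2-methoxyphenyl) acetate, also called 4-acetoxy-3-methoxystyrene
Product: 3 methyl 3-[(E)-2-(4-acetoxy-3-methoxyphenyl)ethenyl]-4-hydroxybenzoate
Conditions: Pd(OAc)2 (cat.), NaOAc, Bu4NCl, DMF, 80 °C
Reagents that add atoms: none
Why: Mizoroki–Heck coupling of an aryl iodide with a styrene should give the E-stilbene by syn insertion and syn β-hydride elimination, and the acetate keeps the para-oxygenated styrene from polymerising or forming a quinone methide at this stage.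

Step 2
Reactants: 3 methyl 3-[(E)-2-(4-acetoxy-3-methoxyphenyl)ethenyl]-4-hydroxybenzoate
Product: 4 methyl 4-hydroxy-3-[(E)-2-(4-hydroxy-3-methoxyphenyl)ethenyl]benzoate
Conditions: K2CO3 (0.2 equiv), MeOH, rt, N2; aq. NH4Cl
Reagents that add atoms: none
Why: Base-catalysed methanolysis (transesterification) of the aryl acetate should free the ring B phenol, while the same exchange at the methyl ester is degenerate.

Step 3
Reactants: 4 methyl 4-hydroxy-3-[(E)-2-(4-hydroxy-3-methoxyphenyl)ethenyl]benzoate; 5 3,5-dimethoxyphenylboronic acid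
Product: 7 methyl (2S,3S)-3-(3,5-dimethoxyphenyl)-2-(4-hydroxy-3-methoxyphenyl)-2,3-dihydro-1-benzofuran-5-carboxylate, via p-quinone methide 6 (not isolated)
Conditions: Pd(MeCN)2(OTs)2 (cat.), (S)-4-tert-butyl-2-[5-(trifluoromethyl)pyridin-2-yl]-4,5-dihydrooxazole (cat.), Cu(OTf)2 (cat.), KHCO3 (0.5 equiv), 3 Å MS, O2 (1 atm), DMF, rt
Reagents that add atoms: none
Why: Proposed new method: aryl transfer from boron to ligated divalent palladium gives an aryl–palladium species that adds syn across the stilbene double bond, the 3,5-dimethoxyphenyl group going to C3 and palladium to C2; the C2–Pd bond next to the 4-hydroxyaryl ring then breaks heterolytically with loss of zerovalent palladium to give p-quinone methide 6, the ring A phenoxide adds to its exocyclic carbon (O1–C2), and Cu(OTf)2/O2 return palladium to the divalent state. The closest known reaction types are the enantioselective palladium-catalysed difunctionalisation of vinylphenols through quinone methides and the oxidative Heck arylation of alkenes with arylboronic acids under pyridine–oxazoline ligands; neither has been shown with a stilbene acceptor and an internal phenol as the second nucleophile. The dihydrofuran ring closes by a 5-exo-trig oxa-conjugate addition onto the quinone methide. C3 is set in the migratory insertion, where the chiral ligand selects the alkene face; C2 is set in the ring closure under control of C3, the 2-aryl group settling trans to the 3-aryl group, which is also the thermodynamic outcome because the closure can reverse through 6. The step needs aryl delivery to C3 and not to C2, and quinone methide formation ahead of β-hydride elimination: the para ester makes the ring A phenol the more acidic one (by roughly two pKa units, estimated from methyl 4-hydroxybenzoate and guaiacol), so bicarbonate ionises ring A selectively and its ortho-phenoxide polarises the alkene toward palladium at C2, while the free para-hydroxyl of ring B gives the C2–Pd bond its heterolytic exit.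

Step 4
Reactants: 7 methyl (2S,3S)-3-(3,5-dimethoxyphenyl)-2-(4-hydroxy-3-methoxyphenyl)-2,3-dihydro-1-benzofuran-5-carboxylate
Product: 8 methyl (2S,3S)-2-(3,4-dimethoxyphenyl)-3-(3,5-dimethoxyphenyl)-2,3-dihydro-1-benzofuran-5-carboxylate
Conditions: MeI, K2CO3, acetone, rt
Reagents that add atoms: iodomethane, CI
Why: Williamson O-methylation of the only free phenol should cap the para-hydroxyl that could otherwise re-open the ring through the quinone methide in the later hydride and base steps.

Step 5
Reactants: 8 methyl (2S,3S)-2-(3,4-dimethoxyphenyl)-3-(3,5-dimethoxyphenyl)-2,3-dihydro-1-benzofuran-5-carboxylate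
Product: 9 [(2S,3S)-2-(3,4-dimethoxyphenyl)-3-(3,5-dimethoxyphenyl)-2,3-dihydro-1-benzofuran-5-yl]methanol
Conditions: i-Bu2AlH, CH2Cl2, −78 → 0 °C; aq. potassium sodium tartrate
Reagents that add atoms: none
Why: Hydride reduction of the aryl methyl ester with i-Bu2AlH should give the benzylic alcohol, the aryl ethers and the dihydrofuran ring being inert to the reagent.

Step 6
Reactants: 9 [(2S,3S)-2-(3,4-dimethoxyphenyl)-3-(3,5-dimethoxyphenyl)-2,3-dihydro-1-benzofuran-5-yl]methanol
Product: 10 (2S,3S)-2-(3,4-dimethoxyphenyl)-3-(3,5-dimethoxyphenyl)-2,3-dihydro-1-benzofuran-5-carbaldehyde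
Conditions: activated MnO2, CH2Cl2, rt
Reagents that add atoms: none
Why: Heterogeneous MnO2 oxidation is selective for benzylic alcohols and should stop at the aldehyde under neutral conditions that leave C2 and C3 untouched.

Step 7
Reactants: 10 (2S,3S)-2-(3,4-dimethoxyphenyl)-3-(3,5-dimethoxyphenyl)-2,3-dihydro-1-benzofuran-5-carbaldehyde; 11 diethyl [(3,5-dimethoxyphenyl)methyl]phosphonate
Product: 12 (2S,3S)-2-(3,4-dimethoxyphenyl)-3-(3,5-dimethoxyphenyl)-5-[(E)-2-(3,5-dimethoxyphenyl)ethenyl]-2,3-dihydro-1-benzofuran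
Conditions: NaH, THF, 0 °C → rt
Reagents that add atoms: none
Why: Horner–Wadsworth–Emmons olefination of a non-enolisable aryl aldehyde with a benzylic phosphonate anion should give the E-stilbene through the reversible, anti-selective addition and syn elimination of phosphate.

Step 8
Reactants: 12 (2S,3S)-2-(3,4-dimethoxyphenyl)-3-(3,5-dimethoxyphenyl)-5-[(E)-2-(3,5-dimethoxyphenyl)ethenyl]-2,3-dihydro-1-benzofuran
Product: 13 4-[(2S,3S)-3-(3,5-dihydroxyphenyl)-5-[(E)-2-(3,5-dihydroxyphenyl)ethenyl]-2,3-dihydro-1-benzofuran-2-yl]benzene-1,2-diol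
Conditions: BBr3 (excess), CH2Cl2, −78 → 0 °C, dark; H2O
Reagents that add atoms: none
Why: Lewis-acid ether cleavage with BBr3 (bromide attack at each O-methyl carbon) should free all six phenols; C3 is not touched, and any reversible ionisation at C2 returns to the favoured trans isomer.

**Compound list**

1 | methyl 4-hydroxy-3-iodobenzoate | COC(=O)c1ccc(O)c(I)c1 | starting material
2 | (4-ethenyl-2-methoxyphenyl) acetate | C=Cc1ccc(OC(C)=O)c(OC)c1 | starting material
3 | methyl 3-[(E)-2-(4-acetoxy-3-methoxyphenyl)ethenyl]-4-hydroxybenzoate | COC(=O)c1ccc(O)c(c1)/C=C/c1ccc(OC(C)=O)c(OC)c1 | intermediate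
4 | methyl 4-hydroxy-3-[(E)-2-(4-hydroxy-3-methoxyphenyl)ethenyl]benzoate | COC(=O)c1ccc(O)c(c1)/C=C/c1ccc(O)c(OC)c1 | intermediate
5 | 3,5-dimethoxyphenylboronic acid | COc1cc(OC)cc(B(O)O)c1 | starting material
6 | methyl 3-[(1S)-1-(3,5-dimethoxyphenyl)-2-(3-methoxy-4-oxocyclohexa-2,5-dien-1-ylidene)ethyl]-4-hydroxybenzoate (exocyclic double-bond geometry not defined) | COC(=O)c1ccc(O)c(c1)[C@H](c1cc(OC)cc(OC)c1)C=C1C=CC(=O)C(OC)=C1 | intermediate (not isolated)
7 | methyl (2S,3S)-3-(3,5-dimethoxyphenyl)-2-(4-hydroxy-3-methoxyphenyl)-2,3-dihydro-1-benzofuran-5-carboxylate | COC(=O)c1ccc2c(c1)[C@H](c1cc(OC)cc(OC)c1)[C@@H](c1ccc(O)c(OC)c1)O2 | intermediate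
8 | methyl (2S,3S)-2-(3,4-dimethoxyphenyl)-3-(3,5-dimethoxyphenyl)-2,3-dihydro-1-benzofuran-5-carboxylate | COC(=O)c1ccc2c(c1)[C@H](c1cc(OC)cc(OC)c1)[C@@H](c1ccc(OC)c(OC)c1)O2 | intermediate
9 | [(2S,3S)-2-(3,4-dimethoxyphenyl)-3-(3,5-dimethoxyphenyl)-2,3-dihydro-1-benzofuran-5-yl]methanol | OCc1ccc2c(c1)[C@H](c1cc(OC)cc(OC)c1)[C@@H](c1ccc(OC)c(OC)c1)O2 | intermediate
10 | (2S,3S)-2-(3,4-dimethoxyphenyl)-3-(3,5-dimethoxyphenyl)-2,3-dihydro-1-benzofuran-5-carbaldehyde | O=Cc1ccc2c(c1)[C@H](c1cc(OC)cc(OC)c1)[C@@H](c1ccc(OC)c(OC)c1)O2 | intermediate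
11 | diethyl [(3,5-dimethoxyphenyl)methyl]phosphonate | CCOP(=O)(Cc1cc(OC)cc(OC)c1)OCC | starting material
12 | (2S,3S)-2-(3,4-dimethoxyphenyl)-3-(3,5-dimethoxyphenyl)-5-[(E)-2-(3,5-dimethoxyphenyl)ethenyl]-2,3-dihydro-1-benzofuran | COc1cc(OC)cc(/C=C/c2ccc3c(c2)[C@H](c2cc(OC)cc(OC)c2)[C@@H](c2ccc(OC)c(OC)c2)O3)c1 | intermediate
13 | 4-[(2S,3S)-3-(3,5-dihydroxyphenyl)-5-[(E)-2-(3,5-dihydroxyphenyl)ethenyl]-2,3-dihydro-1-benzofuran-2-yl]benzene-1,2-diol | Oc1cc(O)cc(/C=C/c2ccc3c(c2)[C@H](c2cc(O)cc(O)c2)[C@@H](c2ccc(O)c(O)c2)O3)c1 | target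

**Totals**

Total step count: 8. Longest linear sequence: 8 steps (1 → 13); compounds 2, 5 and 11 are bought and enter at steps 1, 3 and 7.

**Steps most likely to fail**

1. Step 3 (carries the label). Several processes could divert it:
- Aryl migration to C2 instead of C3, which leaves palladium next to ring A and ends in β-hydride elimination to a triarylethylene. This is the main risk, because the regiochemical argument rests on selective ionisation of ring A and is untested.
- β-Hydride elimination from the C2 palladium alkyl before the quinone methide forms.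
- Weak facial discrimination by the ligand on a 1,2-diaryl alkene.
- Copper-mediated O-arylation of the phenols by the boronic acid, oxidative coupling of the electron-rich hydroxystilbene, or palladium-mediated oxidative cyclisation to a 2-arylbenzofuran.

Fallback, known chemistry only: the dihydrofuran ring is built by an enantioselective carbene C–H insertion. The fallback sets out from boronic acid 5 and comes back to the route at 12. 4-Bromo-2-iodophenol is O-alkylated with 3,4-dimethoxybenzyl chloride (K2CO3, DMF) to 4-bromo-1-[(3,4-dimethoxyphenyl)methoxy]-2-iodobenzene F1. Carbonylative Suzuki–Miyaura coupling of F1 with 5 at the iodide (CO 1 atm, PdCl2(PPh3)2, K2CO3, anisole, 80 °C) should give {5-bromo-2-[(3,4-dimethoxyphenyl)methoxy]phenyl}(3,5-dimethoxyphenyl)methanone F2. Hydrazine hydrate (EtOH, AcOH, reflux) converts it into [{5-bromo-2-[(3,4-dimethoxyphenyl)methoxy]phenyl}(3,5-dimethoxyphenyl)methylidene]hydrazine F3. Oxidation with MnO2 (CH2Cl2, 0 °C) gives 4-bromo-2-[diazo(3,5-dimethoxyphenyl)methyl]-1-[(3,4-dimethoxyphenyl)methoxy]benzene F4, which is used without isolation. With Rh2(S-PTAD)4, the dirhodium tetrakis[(S)-(1-adamantyl)(phthalimido)acetate] (or its antipode, whichever gives 3S), the donor/donor carbene should insert into the benzylic C–H bond of the ether and give the cis compound (2R,3S)-5-bromo-2-(3,4-dimethoxyphenyl)-3-(3,5-dimethoxyphenyl)-2,3-dihydro-1-benzofuran F5. Brief treatment with CF3CO2H in CH2Cl2 should equilibrate C2 through the para-methoxybenzylic cation, with C3 untouched, to the trans compound (2S,3S)-5-bromo-2-(3,4-dimethoxyphenyl)-3-(3,5-dimethoxyphenyl)-2,3-dihydro-1-benzofuran F6. Mizoroki–Heck coupling of F6 with 3,5-dimethoxystyrene (Pd(OAc)2, P(o-tol)3, NaOAc, DMF, 120 °C) then gives 12, so steps 4 to 7 are not needed.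

2. Step 8. The Lewis acid may ionise the C2–O1 bond of the electron-rich dihydrofuran and open the ring. Acid formed in the flask may add to or cyclise the stilbene, and sixfold ether cleavage may stop short.

Fallback: the ethers are cleaved before the stilbene exists and the phenols are carried as silyl ethers, so the last step is a fluoride desilylation. The fallback sets out from aldehyde 10 and comes back at 13. In 10 the ring oxygen is deactivated by the para formyl group; BBr3 (CH2Cl2, −78 → 0 °C) should give (2S,3S)-2-(3,4-dihydroxyphenyl)-3-(3,5-dihydroxyphenyl)-2,3-dihydro-1-benzofuran-5-carbaldehyde F7. Silylation (t-BuMe2SiCl, imidazole, DMF) gives (2S,3S)-2-[3,4-bis(tert-butyldimethylsilyloxy)phenyl]-3-[3,5-bis(tert-butyldimethylsilyloxy)phenyl]-2,3-dihydro-1-benzofuran-5-carbaldehyde F8. Wittig methylenation (Ph3P=CH2, THF, 0 °C) gives (2S,3S)-2-[3,4-bis(tert-butyldimethylsilyloxy)phenyl]-3-[3,5-bis(tert-butyldimethylsilyloxy)phenyl]-5-ethenyl-2,3-dihydro-1-benzofuran F9. Mizoroki–Heck coupling of F9 with 5-bromobenzene-1,3-diol (Pd(OAc)2, P(o-tol)3, NaOAc, DMF, 100 °C) gives 5-[(E)-2-{(2S,3S)-2-[3,4-bis(tert-butyldimethylsilyloxy)phenyl]-3-[3,5-bis(tert-butyldimethylsilyloxy)phenyl]-2,3-dihydro-1-benzofuran-5-yl}ethenyl]benzene-1,3-diol F10. Bu4NF buffered with AcOH (THF, 0 °C) then frees 13; silyl groups lost in part during the Heck step converge here.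

3. Step 4. Under carbonate the free para-hydroxyl can push open the dihydrofuran ring through the quinone methide, because the ring A phenoxide with its para ester is a good leaving group. The opened form may lose the C3 proton (loss of both stereocentres) or be O-methylated on ring A.

Fallback: the order of operations is changed so that the leaving-group activation is removed before any base is used. The fallback sets out from 7 and comes back at 9. Reduction of 7 with i-Bu2AlH (excess, one equivalent being spent on the phenol; CH2Cl2, −78 → 0 °C) should give 4-[(2S,3S)-3-(3,5-dimethoxyphenyl)-5-(hydroxymethyl)-2,3-dihydro-1-benzofuran-2-yl]-2-methoxyphenol F11, in which ring A no longer carries the ester. Selective phenol O-methylation (MeI, K2CO3, acetone, rt) then gives 9.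

**Further compounds**

F1 | step 3 | 4-bromo-1-[(3,4-dimethoxyphenyl)methoxy]-2-iodobenzene | COc1ccc(COc2ccc(Br)cc2I)cc1OC
F2 | step 3 | {5-bromo-2-[(3,4-dimethoxyphenyl)methoxy]phenyl}(3,5-dimethoxyphenyl)methanone | COc1ccc(COc2ccc(Br)cc2C(=O)c2cc(OC)cc(OC)c2)cc1OC
F3 | step 3 | [{5-bromo-2-[(3,4-dimethoxyphenyl)methoxy]phenyl}(3,5-dimethoxyphenyl)methylidene]hydrazine | COc1ccc(COc2ccc(Br)cc2C(=NN)c2cc(OC)cc(OC)c2)cc1OC
F4 | step 3 | 4-bromo-2-[diazo(3,5-dimethoxyphenyl)methyl]-1-[(3,4-dimethoxyphenyl)methoxy]benzene | COc1ccc(COc2ccc(Br)cc2C(=[N+]=[N-])c2cc(OC)cc(OC)c2)cc1OC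
F5 | step 3 | (2R,3S)-5-bromo-2-(3,4-dimethoxyphenyl)-3-(3,5-dimethoxyphenyl)-2,3-dihydro-1-benzofuran | Brc1ccc2c(c1)[C@H](c1cc(OC)cc(OC)c1)[C@H](c1ccc(OC)c(OC)c1)O2
F6 | step 3 | (2S,3S)-5-bromo-2-(3,4-dimethoxyphenyl)-3-(3,5-dimethoxyphenyl)-2,3-dihydro-1-benzofuran | Brc1ccc2c(c1)[C@H](c1cc(OC)cc(OC)c1)[C@@H](c1ccc(OC)c(OC)c1)O2
F7 | step 8 | (2S,3S)-2-(3,4-dihydroxyphenyl)-3-(3,5-dihydroxyphenyl)-2,3-dihydro-1-benzofuran-5-carbaldehyde | O=Cc1ccc2c(c1)[C@H](c1cc(O)cc(O)c1)[C@@H](c1ccc(O)c(O)c1)O2
F8 | step 8 | (2S,3S)-2-[3,4-bis(tert-butyldimethylsilyloxy)phenyl]-3-[3,5-bis(tert-butyldimethylsilyloxy)phenyl]-2,3-dihydro-1-benzofuran-5-carbaldehyde | O=Cc1ccc2c(c1)[C@H](c1cc(O[Si](C)(C)C(C)(C)C)cc(O[Si](C)(C)C(C)(C)C)c1)[C@@H](c1ccc(O[Si](C)(C)C(C)(C)C)c(O[Si](C)(C)C(C)(C)C)c1)O2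
F9 | step 8 | (2S,3S)-2-[3,4-bis(tert-butyldimethylsilyloxy)phenyl]-3-[3,5-bis(tert-butyldimethylsilyloxy)phenyl]-5-ethenyl-2,3-dihydro-1-benzofuran | C=Cc1ccc2c(c1)[C@H](c1cc(O[Si](C)(C)C(C)(C)C)cc(O[Si](C)(C)C(C)(C)C)c1)[C@@H](c1ccc(O[Si](C)(C)C(C)(C)C)c(O[Si](C)(C)C(C)(C)C)c1)O2
F10 | step 8 | 5-[(E)-2-{(2S,3S)-2-[3,4-bis(tert-butyldimethylsilyloxy)phenyl]-3-[3,5-bis(tert-butyldimethylsilyloxy)phenyl]-2,3-dihydro-1-benzofuran-5-yl}ethenyl]benzene-1,3-diol | Oc1cc(O)cc(/C=C/c2ccc3c(c2)[C@H](c2cc(O[Si](C)(C)C(C)(C)C)cc(O[Si](C)(C)C(C)(C)C)c2)[C@@H](c2ccc(O[Si](C)(C)C(C)(C)C)c(O[Si](C)(C)C(C)(C)C)c2)O3)c1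
F11 | step 4 | 4-[(2S,3S)-3-(3,5-dimethoxyphenyl)-5-(hydroxymethyl)-2,3-dihydro-1-benzofuran-2-yl]-2-methoxyphenol | OCc1ccc2c(c1)[C@H](c1cc(OC)cc(OC)c1)[C@@H](c1ccc(O)c(OC)c1)O2
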